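**Plan**
Retrosynthesis: the 9α-OH is removed first (oxidation of the C11 aldehyde enol ether), the C7=C8 bond is traced back to a C7 nitro group (loss of HNO2), and ring B is then cut at C6–C7 and C8–C9.
These two cuts take out C7–C8 with C12 as a β-nitroacrolein acetal and leave a ring A 1,5-dialdehyde (C11–C9–C10–C5–C6), whose two formyl groups go back to the allyl and vinyl groups of a trans-2-allyl-3-vinylcyclohexanone.
Enabling feature: in ring B the carbinol carbon C6 and C9, the α-carbon of the C11 aldehyde, flank C7=C8(C12HO). With NO2 on C7 every atom reacts with its natural polarity (C9 enamine to C8, C7 nitronate to the C6 aldehyde), and the nitro group then leaves to give the enal.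
Forward order: ring A (conjugate vinylation/allylation, reduction, acetylation, double ozonolysis), then ring B in one domino step, then nitrite loss, acetylation and C9 hydroxylation.
Stereochemistry: C5 by the catalyst in the conjugate addition, C10 by anti allylation, C1 by reagent-controlled reduction, C6 by the reversible nitroaldol closure (equatorial 6α-OH), C9 by α-face oxidation opposite the axial C10 methyl.

Key step: step 7

Remark: drimane numbering is used for the bicyclic compounds (decalin C1–C10, C11 on C9, C12 on C8; β is the face of the C10 methyl, α the opposite face).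
Remark: the C9 formyl group of the key-step product and of the three compounds after it is drawn α (the syn-Michael outcome); this centre becomes trigonal in the last step, so either C9 epimer serves.
Remark: in step 1 the ligand enantiomer is the one that gives the (3S) product, to be fixed by a test reaction; the enone and the aqueous 2,2-dimethoxyacetaldehyde are taken as catalogue compounds.

Step 1
Reactants: 1 2,4,4-trimethylcyclohex-2-en-1-one; 2 vinylmagnesium bromide; 3 allyl bromide
Product: 5 (2R,3S)-3-ethenyl-2,4,4-trimethyl-2-(prop-2-en-1-yl)cyclohexan-1-one, via magnesium enolate 4 (not isolated)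
Conditions: CuBr·SMe2 (5 mol %), (R)-1-[(S)-2-(diphenylphosphino)ferrocenyl]ethyldicyclohexylphosphine (6 mol %), 2, t-BuOMe, −78 °C; then 3, DMPU, −78 °C → rt
Reagents that add atoms: none
Why: Copper-catalysed asymmetric conjugate addition of a Grignard reagent to a 2-substituted cyclic enone with trapping of the magnesium enolate, in which the chiral vinylcopper species sets C3 and the tetrasubstituted enolate is C-allylated anti to the neighbouring pseudoaxial vinyl group, so that the quaternary centre forms with allyl trans to vinyl.

Step 2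
Reactants: 5 (2R,3S)-3-ethenyl-2,4,4-trimethyl-2-(prop-2-en-1-yl)cyclohexan-1-one
Product: 6 (1R,2R,3S)-3-ethenyl-2,4,4-trimethyl-2-(prop-2-en-1-yl)cyclohexan-1-ol
Conditions: (S)-1-methyl-3,3-diphenyltetrahydro-1H,3H-pyrrolo[1,2-c][1,3,2]oxazaborole ((S)-Me-CBS, 20 mol %), catecholborane, toluene, −78 °C; aq. NaOH work-up
Reagents that add atoms: none
Why: Corey–Bakshi–Shibata reduction, in which the oxazaborolidine treats the quaternary C2 flank as the large group and delivers hydride to the face syn to the allyl group to give the (1R) alcohol cis to the C2 methyl, while catecholborane leaves the terminal alkenes alone at this temperature and any minor enantiomer of 5 ends as a separable diastereomer.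

Step 3
Reactants: 6 (1R,2R,3S)-3-ethenyl-2,4,4-trimethyl-2-(prop-2-en-1-yl)cyclohexan-1-ol
Product: 7 (1R,2R,3S)-3-ethenyl-2,4,4-trimethyl-2-(prop-2-en-1-yl)cyclohexyl acetate
Conditions: Ac2O, Et3N, 4-(dimethylamino)pyridine (10 mol %), CH2Cl2, rt
Reagents that add atoms: acetic anhydride, CC(=O)OC(C)=O
Why: Nucleophile-catalysed acylation of the hindered secondary alcohol, which touches no stereocentre and installs the final C1 acetate before any aldehyde is present.

Step 4
Reactants: 7 (1R,2R,3S)-3-ethenyl-2,4,4-trimethyl-2-(prop-2-en-1-yl)cyclohexyl acetate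
Product: 8 (1R,2R,3S)-3-formyl-2,4,4-trimethyl-2-(2-oxoethyl)cyclohexyl acetate
Conditions: O3, CH2Cl2, −78 °C; then PPh3, −78 °C → rt
Reagents that add atoms: ozone, O=[O+][O-]
Why: Ozonolysis with reductive work-up cleaves both terminal alkenes at once, the vinyl group to the ring carbaldehyde (C6) and the allyl group to the acetaldehyde chain (C9–C11), under neutral conditions that leave the epimerisable C3 centre untouched.

Step 5
Reactants: 9 nitromethane; 10 2,2-dimethoxyacetaldehyde
Product: 11 3,3-dimethoxy-1-nitropropan-2-ol (racemic)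
Conditions: K2CO3 (5 mol %), H2O–THF, 0 °C → rt
Reagents that add atoms: none
Why: Base-catalysed Henry (nitroaldol) addition of nitromethane to a non-enolisable, electron-poor aldehyde; the carbinol centre formed is racemic and disappears in step 6.

Step 6
Reactants: 11 3,3-dimethoxy-1-nitropropan-2-ol
Product: 13 (E)-3,3-dimethoxy-1-nitroprop-1-ene, via nitro mesylate 12 (not isolated)
Conditions: MsCl, Et3N, CH2Cl2, −20 °C → 0 °C
Reagents that add atoms: none
Why: Mesylation followed by E1cB elimination of the β-nitro alcohol (nitroaldol dehydration) gives the thermodynamically preferred E nitroalkene.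

Step 7
Reactants: 8 (1R,2R,3S)-3-formyl-2,4,4-trimethyl-2-(2-oxoethyl)cyclohexyl acetate; 13 (E)-3,3-dimethoxy-1-nitroprop-1-ene
Product: 15 1β-acetoxy-6α-hydroxy-12,12-dimethoxy-7β-nitro-9-epi-drimane-11-al, via open-chain Michael adduct 14 (not isolated)
Conditions: (R)-2-[diphenyl(trimethylsilyloxy)methyl]pyrrolidine (20 mol %), 4-nitrophenol (20 mol %), toluene, 0 °C → rt; then Et3N (20 mol %), rt
Reagents that add atoms: none
Why: The secondary amine condenses only with the unhindered C11 aldehyde of 8 (the C6 aldehyde sits on a tertiary carbon between two quaternary carbons and cannot form an enamine), and the E-enamine adds through C9 to the nitro-β carbon of 13 in a synclinal transition state, forming C8–C9; the C7 nitronate then adds to the C6 aldehyde (intramolecular Henry reaction), forming C6–C7 and closing ring B. The closest known reaction type is the diarylprolinol silyl ether catalysed Michael/Henry domino reaction of pentane-1,5-dials with nitroalkenes, and 8 is such a 1,5-dial (C11–C9–C10–C5–C6) with its two central carbons held in ring A. Ring B closes in the 6-(enolexo)-exo-trig mode and can only become trans-fused, because C5 and C10 are already fixed trans in 8. C8 and C9 are set by the catalyst, which shields one enamine face and directs the nitroalkene face (the (R)-catalyst should give the 8S,9R syn adduct with the dimethoxymethyl group equatorial; both centres are erased later, C8 in step 8 and C9 in step 10). C7 and C6 are set under thermodynamic control, because the nitroaldol step and the α-nitro centre equilibrate under the basic conditions, and the arrangement with equatorial 7β-NO2 and 6α-OH should win since a 6β-hydroxyl would be 1,3-diaxial to both the C10 and the C4β methyl groups. The selectivities needed are site selectivity between the two aldehydes and clean 1,4-addition, secured by the steric difference of the two formyl groups and by the nitro group, which makes C7 nucleophilic and C8 electrophilic and is later lost as nitrite to give the C7=C8 bond.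

Step 8
Reactants: 15 1β-acetoxy-6α-hydroxy-12,12-dimethoxy-7β-nitro-9-epi-drimane-11-al
Product: 17 1β-acetoxy-6α-hydroxy-9-epi-drim-7-ene-11,12-dial, via nitro dialdehyde 16 (not isolated)
Conditions: CF3CO2H–H2O (9:1), CH2Cl2, 0 °C; then Et3N, CH2Cl2, 0 °C
Reagents that add atoms: water, O
Why: Acid hydrolysis of the dimethyl acetal unmasks the C12 aldehyde, whose now acidic C8–H allows E1cB loss of nitrite (β-nitro carbonyl to enal elimination), which places the double bond at C7=C8 and leaves the C6 carbinol centre unchanged.

Step 9
Reactants: 17 1β-acetoxy-6α-hydroxy-9-epi-drim-7-ene-11,12-dial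
Product: 18 1β,6α-diacetoxy-9-epi-drim-7-ene-11,12-dial
Conditions: Ac2O, pyridine, CH2Cl2, 0 °C → rt
Reagents that add atoms: acetic anhydride, CC(=O)OC(C)=O
Why: Acetylation of the unhindered equatorial allylic alcohol under mild pyridine conditions proceeds with retention at C6 and is done only after the nitro group has gone, so that no nitroalkene can form by loss of acetate.

Step 10
Reactants: 18 1β,6α-diacetoxy-9-epi-drim-7-ene-11,12-dial
Product: 21 1β,6α-diacetoxy-9α-hydroxydrim-7-ene-11,12-dial, via silyl dienol ether 19 (not isolated), via silyloxy epoxide 20 (not isolated)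
Conditions: Me3SiOTf, Et3N, CH2Cl2, −78 °C; dimethyldioxirane, acetone, −78 → −20 °C; then citric acid, THF–H2O, 0 °C
Reagents that add atoms: dimethyldioxirane, CC1(C)OO1
Why: Rubottom oxidation, in which soft enolisation of the saturated C11 aldehyde (its C9–H is both α to the formyl group and allylic) gives the silyl dienol ether, dimethyldioxirane epoxidises the electron-rich C9=C11 bond from the α face opposite the axial C10 methyl, and mild acid releases the 9α-hydroxy aldehyde with the acetates intact.

**Compound list**
1 | 2,4,4-trimethylcyclohex-2-en-1-one | CC1=CC(C)(C)CCC1=O | starting material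
2 | vinylmagnesium bromide | C=C[Mg]Br | starting material
3 | allyl bromide (3-bromoprop-1-ene) | C=CCBr | starting material
4 | bromomagnesium (3S)-3-ethenyl-2,4,4-trimethylcyclohex-1-en-1-olate | CC1=C(O[Mg]Br)CCC(C)(C)[C@@H]1C=C | intermediate
5 | (2R,3S)-3-ethenyl-2,4,4-trimethyl-2-(prop-2-en-1-yl)cyclohexan-1-one (allyl trans to vinyl) | C=CC[C@@]1(C)C(=O)CCC(C)(C)[C@@H]1C=C | intermediate
6 | (1R,2R,3S)-3-ethenyl-2,4,4-trimethyl-2-(prop-2-en-1-yl)cyclohexan-1-ol (OH cis to the C2 methyl) | C=CC[C@@]1(C)[C@H](O)CCC(C)(C)[C@@H]1C=C | intermediate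
7 | (1R,2R,3S)-3-ethenyl-2,4,4-trimethyl-2-(prop-2-en-1-yl)cyclohexyl acetate | C=CC[C@@]1(C)[C@H](OC(C)=O)CCC(C)(C)[C@@H]1C=C | intermediate
8 | (1R,2R,3S)-3-formyl-2,4,4-trimethyl-2-(2-oxoethyl)cyclohexyl acetate | O=CC[C@@]1(C)[C@H](OC(C)=O)CCC(C)(C)[C@@H]1C=O | intermediate
9 | nitromethane | C[N+](=O)[O-] | starting material
10 | 2,2-dimethoxyacetaldehyde | COC(OC)C=O | starting material
11 | 3,3-dimethoxy-1-nitropropan-2-ol (racemic) | COC(OC)C(O)C[N+](=O)[O-] | intermediate
12 | 1,1-dimethoxy-3-nitropropan-2-yl methanesulfonate (racemic) | COC(OC)C(OS(C)(=O)=O)C[N+](=O)[O-] | intermediate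
13 | (E)-3,3-dimethoxy-1-nitroprop-1-ene | COC(OC)/C=C/[N+](=O)[O-] | intermediate
14 | (1R,2R,3S)-2-[(2R,3S)-3-(dimethoxymethyl)-4-nitro-1-oxobutan-2-yl]-3-formyl-2,4,4-trimethylcyclohexyl acetate (9R,8S in drimane numbering) | O=C[C@H]([C@@H](C[N+](=O)[O-])C(OC)OC)[C@@]1(C)[C@H](OC(C)=O)CCC(C)(C)[C@@H]1C=O | intermediate
15 | 1β-acetoxy-6α-hydroxy-12,12-dimethoxy-7β-nitro-9-epi-drimane-11-al (trans-decalin, 5α-H, 10β-CH3, 8α-CH(OMe)2, 9α-CHO) | O[C@H]1[C@H]([N+](=O)[O-])[C@@H](C(OC)OC)[C@@H](C=O)[C@@]2(C)[C@H](OC(C)=O)CCC(C)(C)[C@H]12 | intermediate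
16 | 1β-acetoxy-6α-hydroxy-7β-nitro-9-epi-drimane-11,12-dial (8α- and 9α-formyl) | O[C@H]1[C@H]([N+](=O)[O-])[C@@H](C=O)[C@@H](C=O)[C@@]2(C)[C@H](OC(C)=O)CCC(C)(C)[C@H]12 | intermediate
17 | 1β-acetoxy-6α-hydroxy-9-epi-drim-7-ene-11,12-dial (9α-formyl) | O[C@H]1C=C(C=O)[C@@H](C=O)[C@@]2(C)[C@H](OC(C)=O)CCC(C)(C)[C@H]12 | intermediate
18 | 1β,6α-diacetoxy-9-epi-drim-7-ene-11,12-dial | CC(=O)O[C@H]1C=C(C=O)[C@@H](C=O)[C@@]2(C)[C@H](OC(C)=O)CCC(C)(C)[C@H]12 | intermediate
19 | (Z)-1β,6α-diacetoxy-11-(trimethylsilyloxy)drima-7,9(11)-dien-12-al | CC(=O)O[C@H]1C=C(C=O)/C(=C\O[Si](C)(C)C)[C@@]2(C)[C@H](OC(C)=O)CCC(C)(C)[C@H]12 | intermediate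
20 | 1β,6α-diacetoxy-9α,11-epoxy-11-(trimethylsilyloxy)drim-7-en-12-al | CC(=O)O[C@H]1C=C(C=O)[C@@]3(O[C@@H]3O[Si](C)(C)C)[C@@]2(C)[C@H](OC(C)=O)CCC(C)(C)[C@H]12 | intermediate
21 | 1β,6α-diacetoxy-9α-hydroxydrim-7-ene-11,12-dial | CC(=O)O[C@H]1C=C(C=O)[C@](O)(C=O)[C@@]2(C)[C@H](OC(C)=O)CCC(C)(C)[C@H]12 | target

**Step count and risks**
Total steps: 10. Longest linear sequence: 8 (steps 1, 2, 3, 4, 7, 8, 9, 10); steps 5 and 6 make the nitroalkene in a side branch.

Most likely to fail:

Step 7. Enamine formation next to the quaternary C10 may be too slow for catalytic turnover, or the nitroaldol closure onto the hindered C6 aldehyde may stall at the open-chain stage. The fallback sets out from 8 and comes back at 15. Compound 8 is condensed with one equivalent of (R)-2-[diphenyl(trimethylsilyloxy)methyl]pyrrolidine over 4 Å molecular sieves in CH2Cl2 to give the preformed C11 enamine F1, which is used stoichiometrically. F1 is added to 13 at −20 °C and hydrolysed with aqueous acetic acid, which gives the Michael adduct 14, now isolated. Ring B is then closed in a separate nitroaldol step under equilibrating conditions with a stronger non-nucleophilic base (1,1,3,3-tetramethylguanidine, THF, 0 °C) to give 15.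

Step 1. Enantioface selection may be poor for a vinyl Grignard reagent on this enone with a quaternary γ-carbon, or uncatalysed 1,2-addition may compete. The fallback sets out from 1 and comes back at 6. Compound 1 is treated with the divinylcuprate made from 2 and CuI in THF at −78 °C, without a chiral ligand, and the enolate is trapped with 3. This gives 4 together with the enantiomeric magnesium enolate F2, and from them racemic ketone, that is 5 together with the enantiomeric ketone F3. The step 2 reduction is reagent-controlled and then serves as the resolution: 5 gives 6, and F3 gives the diastereomeric (1R,2S,3R)-alcohol F4, which is removed by chromatography.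

Step 10. Soft enolisation may take the wrong course (γ-deprotonation at C6 of the C12 enal instead of C9–H removal), or the silyl dienol ether may hydrolyse back before oxidation. The fallback sets out from 18 and comes back at 21. Compound 18 is deprotonated at its most acidic position, C9–H, with one equivalent of KN(SiMe3)2 in THF at −78 °C to give the potassium dienolate F5. F5 is oxidised in the same flask with 2-(phenylsulfonyl)-3-phenyloxaziridine from the α face and quenched with aqueous NH4Cl to give 21.

**Further compounds**
F1 | step 7 | C11 (E)-enamine of 8 with (R)-2-[diphenyl(trimethylsilyloxy)methyl]pyrrolidine | C[Si](C)(C)OC(c1ccccc1)(c1ccccc1)[C@H]1CCCN1/C=C/[C@@]2(C)[C@H](OC(C)=O)CCC(C)(C)[C@@H]2C=O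
F2 | step 1 | bromomagnesium (3R)-3-ethenyl-2,4,4-trimethylcyclohex-1-en-1-olate (enantiomer of 4) | CC1=C(O[Mg]Br)CCC(C)(C)[C@H]1C=C
F3 | step 1 | (2S,3R)-3-ethenyl-2,4,4-trimethyl-2-(prop-2-en-1-yl)cyclohexan-1-one (enantiomer of 5) | C=CC[C@]1(C)C(=O)CCC(C)(C)[C@H]1C=C
F4 | step 1 | (1R,2S,3R)-3-ethenyl-2,4,4-trimethyl-2-(prop-2-en-1-yl)cyclohexan-1-ol | C=CC[C@]1(C)[C@H](O)CCC(C)(C)[C@H]1C=C
F5 | step 10 | potassium (Z)-dienolate of 18 (C9=C11 enolate) | CC(=O)O[C@H]1C=C(C=O)/C(=C\[O-])[C@@]2(C)[C@H](OC(C)=O)CCC(C)(C)[C@H]12.[K+]
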